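**Retrosynthetic overview**
1. Target 14 ⇐ diosmetin 12 by sulfation of O7–H and O3'–H; O5–H is held in a hydrogen bond to the C4 carbonyl and stays free.
2. 12 ⇐ 5,7-difluoroflavone 8: both ring A fluorides are exchanged for benzyloxy by SNAr, then three benzyl ethers are removed by hydrogenolysis.
3. 8 ⇐ 1,3-diketone 6: ring C is closed at O1–C8a by attack of the diketone enolate oxygen on an ortho C–F of the 2,4,6-trifluorophenyl ring.
4. 6 ⇐ O-benzyl isoacetovanillone 2 + 2,4,6-trifluorobenzoyl chloride 3 (enolate C-acylation). Rings A and B are bought; ring C is the only ring formed.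
5. Feature: in ring A the carbons C5, C7 and C8a all lie ortho or para to C4a, which carries the C4 carbonyl, so O1, O5 and O7 can each enter by displacement of a carbonyl-activated fluoride.

Key step: step 3

Remark: the target is drawn as the free bis(hydrogen sulfate), so the route ends at this acid, released from its pyridinium salt on a sulfonic acid resin. It is expected to keep better cold or as an alkali salt.

**Route**

Step 1
Reactants: 1 3-hydroxy-4-methoxyacetophenone
Product: 2 3-benzyloxy-4-methoxyacetophenone
Conditions: BnBr (1.1 equiv), K2CO3 (1.5 equiv), acetone, reflux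
Reagents that add atoms: benzyl bromide, BrCc1ccccc1
Why: Williamson ether synthesis; K2CO3 forms the phenoxide, which is benzylated, while the methyl ketone is not enolised by carbonate.

Step 2
Reactants: 2 3-benzyloxy-4-methoxyacetophenone; 3 2,4,6-trifluorobenzoyl chloride
Product: 6 1-(3-benzyloxy-4-methoxyphenyl)-3-(2,4,6-trifluorophenyl)propane-1,3-dione (largely enolised), via lithium enolate of the methyl ketone 4 (not isolated), via lithium diketonate 5 (not isolated)
Conditions: LiN(SiMe3)2 (2.2 equiv), THF, −78 °C; then 3 (1.0 equiv), −78 → −20 °C; 1 M HCl, 0 °C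
Reagents that add atoms: none
Why: Claisen-type C-acylation of a ketone lithium enolate by an acid chloride, in which the second equivalent of base stores the product as its diketonate so that it neither quenches unreacted enolate nor is acylated again, and the low temperature keeps the C–F bonds untouched.

Step 3
Reactants: 6 1-(3-benzyloxy-4-methoxyphenyl)-3-(2,4,6-trifluorophenyl)propane-1,3-dione
Product: 8 2-(3-benzyloxy-4-methoxyphenyl)-5,7-difluoro-4H-chromen-4-one, via potassium enolate of the diketone 7 (not isolated)
Conditions: K2CO3 (2 equiv), MeCN (about 0.05 M), 60 °C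
Reagents that add atoms: none
Why: K2CO3 should convert 6 into the enolate 7, whose oxygen on the carbon bearing ring B adds to a fluorine-bearing carbon ortho to the ketone (the future C8a) to give a Meisenheimer adduct with the charge delocalised into the C4 carbonyl and stabilised inductively by the two other fluorines, after which fluoride leaves. The closest known reaction type is the base-mediated intramolecular SNAr O-arylation of 1-(2-fluoroaryl)-1,3-diketones to flavones. Ring C closes as a six-membered ring by addition–elimination, formally a 6-exo-trig attack of the enolate oxygen on the C8a=C8 bond of the arene. No stereocentre is formed. The step needs O- over C-arylation and a single site of attack: closure through the central carbon C3 would have to give a four-membered ring and is excluded, and the 2,4,6-trifluorophenyl group has a mirror plane through its C1 and C4, so either ortho carbon leads to the same flavone. The para fluoride is out of reach of the tethered oxygen, and moderate dilution in MeCN (which, unlike DMF, releases no amine nucleophile) should hold back intermolecular displacement.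

Step 4
Reactants: 8 2-(3-benzyloxy-4-methoxyphenyl)-5,7-difluoro-4H-chromen-4-one; 9 benzyl alcohol
Product: 11 5,7-bis(benzyloxy)-2-(3-benzyloxy-4-methoxyphenyl)-4H-chromen-4-one, via 7-benzyloxy-5-fluoro flavone 10 (not isolated)
Conditions: 9 (2.6 equiv), NaH (2.5 equiv), THF, 0 °C; then 8, NMP, rt → 60 °C
Reagents that add atoms: none
Why: Twofold SNAr by sodium benzyloxide, expected first at C7 (para to the C4 carbonyl) and then at C5 (ortho to it), the second aided by Na+ bridging the carbonyl oxygen and the incoming alkoxide; the order does not affect the product.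

Step 5
Reactants: 11 5,7-bis(benzyloxy)-2-(3-benzyloxy-4-methoxyphenyl)-4H-chromen-4-one
Product: 12 diosmetin (5,7-dihydroxy-2-(3-hydroxy-4-methoxyphenyl)-4H-chromen-4-one)
Conditions: H2 (1 atm), 10% Pd/C, THF–MeOH 1:1, rt
Reagents that add atoms: none
Why: Catalytic hydrogenolysis of three aryl benzyl ethers, under which the aryl methyl ether and the aryl-conjugated C2=C3 bond of the chromenone should survive at 1 atm.

Step 6
Reactants: 12 diosmetin
Product: 14 luteolin 4'-methyl ether 7,3'-disulfate (diosmetin 7,3'-bis(hydrogen sulfate)), via bis(pyridinium) 7,3'-disulfate 13 (not isolated)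
Conditions: SO3·pyridine (5 equiv), pyridine, rt; MeOH quench, evaporate; Dowex 50WX8 (H+ form), H2O, 0 °C; lyophilise
Reagents that add atoms: sulfur trioxide–pyridine complex, O=S(=O)([O-])[n+]1ccccc1
Why: O-sulfonation of phenols by an SO3–amine complex, selective for O7 and O3' because O5–H is locked in a six-membered hydrogen bond to the C4 carbonyl and is a poor nucleophile, followed by cation exchange of pyridinium for H+.

**Compound list**
1 | 3-hydroxy-4-methoxyacetophenone | CC(=O)c1ccc(OC)c(O)c1 | starting material
2 | 3-benzyloxy-4-methoxyacetophenone | CC(=O)c1ccc(OC)c(OCc2ccccc2)c1 | intermediate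
3 | 2,4,6-trifluorobenzoyl chloride | O=C(Cl)c1c(F)cc(F)cc1F | starting material
4 | lithium 1-(3-benzyloxy-4-methoxyphenyl)ethenolate | [Li+].[O-]C(=C)c1ccc(OC)c(OCc2ccccc2)c1 | intermediate (not isolated)
5 | lithium (Z)-3-(3-benzyloxy-4-methoxyphenyl)-3-oxido-1-(2,4,6-trifluorophenyl)prop-2-en-1-one (delocalised diketonate, one form drawn) | [Li+].[O-]/C(=C\C(=O)c1c(F)cc(F)cc1F)c1ccc(OC)c(OCc2ccccc2)c1 | intermediate (not isolated)
6 | 1-(3-benzyloxy-4-methoxyphenyl)-3-(2,4,6-trifluorophenyl)propane-1,3-dione | COc1ccc(C(=O)CC(=O)c2c(F)cc(F)cc2F)cc1OCc1ccccc1 | intermediate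
7 | potassium (Z)-3-(3-benzyloxy-4-methoxyphenyl)-3-oxido-1-(2,4,6-trifluorophenyl)prop-2-en-1-one (delocalised enolate, one form drawn) | [K+].[O-]/C(=C\C(=O)c1c(F)cc(F)cc1F)c1ccc(OC)c(OCc2ccccc2)c1 | intermediate (not isolated)
8 | 2-(3-benzyloxy-4-methoxyphenyl)-5,7-difluoro-4H-chromen-4-one | COc1ccc(-c2cc(=O)c3c(F)cc(F)cc3o2)cc1OCc1ccccc1 | intermediate
9 | benzyl alcohol | OCc1ccccc1 | starting material
10 | 7-benzyloxy-2-(3-benzyloxy-4-methoxyphenyl)-5-fluoro-4H-chromen-4-one | COc1ccc(-c2cc(=O)c3c(F)cc(OCc4ccccc4)cc3o2)cc1OCc1ccccc1 | intermediate (not isolated)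
11 | 5,7-bis(benzyloxy)-2-(3-benzyloxy-4-methoxyphenyl)-4H-chromen-4-one | COc1ccc(-c2cc(=O)c3c(OCc4ccccc4)cc(OCc4ccccc4)cc3o2)cc1OCc1ccccc1 | intermediate
12 | diosmetin | COc1ccc(-c2cc(=O)c3c(O)cc(O)cc3o2)cc1O | intermediate
13 | bis(pyridinium) diosmetin 7,3'-disulfate | COc1ccc(-c2cc(=O)c3c(O)cc(OS(=O)(=O)[O-])cc3o2)cc1OS(=O)(=O)[O-].c1cc[nH+]cc1.c1cc[nH+]cc1 | intermediate (not isolated)
14 | luteolin 4'-methyl ether 7,3'-disulfate | COc1ccc(-c2cc(=O)c3c(O)cc(OS(=O)(=O)O)cc3o2)cc1OS(=O)(=O)O | target

**Totals**
Total step count: 6. Longest linear sequence: 6 steps (from 1).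

**Steps most likely to fail**

Step 6. The sulfation may stall at the 7-monosulfate or, if forced, begin to reach O5, and sulfate may be lost by acid-catalysed hydrolysis during cation exchange and drying. The fallback sets out from 12 and installs both sulfates as neutral diesters that can be chromatographed. 2,2,2-Trichloroethyl chlorosulfate (ClS(=O)(=O)OCC(Cl)(Cl)Cl) with NEt3 and DMAP in THF at 0 °C should convert O7–H and O3'–H into the 7,3'-bis(2,2,2-trichloroethyl sulfate) of diosmetin F1, which is purified on silica. Zn dust and ammonium formate in MeOH at rt should then remove both trichloroethyl groups by reductive β-elimination to give diammonium diosmetin 7,3'-disulfate F2. Brief passage of F2 through the H+ resin at 0 °C returns to the route at 14.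

Step 4. The second displacement, at the peri carbon C5, may stop once the C7 benzyloxy donor is in place, or excess alkoxide may add to C2 and open ring C. The fallback sets out from 8. One equivalent of NaOCH2Ph in NMP at 0 °C should give 10, which is now isolated. The C5 fluoride is then exchanged directly for hydroxyl with acetohydroxamic acid and K2CO3 in DMSO at 80 °C: SNAr by the hydroxamate oxygen, then Lossen-type fragmentation of the O-aryl hydroxamate to the phenoxide. This should give 7-benzyloxy-2-(3-benzyloxy-4-methoxyphenyl)-5-hydroxy-4H-chromen-4-one F3. Hydrogenolysis of F3 under the conditions of step 5 returns to the route at 12. If the first benzyloxide entered at C5 instead, the same two operations would still converge on 12.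

Step 2. The enolate may be acylated on oxygen to give the enol ester, or the diketone may be acylated a second time. The fallback sets out from 2 and separates C–C bond formation from the oxidation level. The lithium enolate 4 is added to 2,4,6-trifluorobenzaldehyde (O=Cc1c(F)cc(F)cc1F) in THF at −78 °C to give the racemic aldol 1-(3-benzyloxy-4-methoxyphenyl)-3-hydroxy-3-(2,4,6-trifluorophenyl)propan-1-one F4. Oxidation of F4 with Dess–Martin periodinane in CH2Cl2 at rt returns to the route at 6.

**Further compounds**
F1 | step 6 | diosmetin 7,3'-bis(2,2,2-trichloroethyl sulfate) | COc1ccc(-c2cc(=O)c3c(O)cc(OS(=O)(=O)OCC(Cl)(Cl)Cl)cc3o2)cc1OS(=O)(=O)OCC(Cl)(Cl)Cl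
F2 | step 6 | diammonium diosmetin 7,3'-disulfate | COc1ccc(-c2cc(=O)c3c(O)cc(OS(=O)(=O)[O-])cc3o2)cc1OS(=O)(=O)[O-].[NH4+].[NH4+]
F3 | step 4 | 7-benzyloxy-2-(3-benzyloxy-4-methoxyphenyl)-5-hydroxy-4H-chromen-4-one | COc1ccc(-c2cc(=O)c3c(O)cc(OCc4ccccc4)cc3o2)cc1OCc1ccccc1
F4 | step 2 | 1-(3-benzyloxy-4-methoxyphenyl)-3-hydroxy-3-(2,4,6-trifluorophenyl)propan-1-one (racemic) | COc1ccc(C(=O)CC(O)c2c(F)cc(F)cc2F)cc1OCc1ccccc1
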